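Everything rests on disconnecting ring B, the 1,4-phenylene ring whose C4 carries the ether oxygen to ring C and whose C1 carries the two-carbon chain to ring A, into the four carbons of a 2-aryloxybutadiene and the two alkyne carbons of a terminal ynone. One thermal Diels–Alder reaction forms both new C–C bonds, closes the six-membered carbocycle and sets oxygen and acyl carbon para, so the diaryl ether oxygen comes from a simple phenol acylation and no aryl–oxygen coupling is needed. The diene precursor is the methylenated acrylate of the isovanillin-derived bibenzyl phenol; every other phenol is masked as a methyl ether.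

Key step: step 8

Ring labels: ring A = 3-hydroxyphenyl, ring B = 1,4-phenylene, ring C = the phenol ring bearing the ether oxygen, ring D = the catechol ring.

Remark on the chemistry: the target is achiral. The alkene geometry of the stilbene intermediate and the carbinol centres of two transient intermediates are erased within the route and are therefore not controlled.

Step 1
Reactants: 1 2,3-dimethoxybenzyl alcohol
Product: 2 (2,3-dimethoxybenzyl)triphenylphosphonium bromide
Conditions: Ph3P·HBr (1.05 equiv), MeCN, reflux
Reagents that add atoms: triphenylphosphine hydrobromide, Br.c1ccc(cc1)P(c1ccccc1)c1ccccc1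
Why: Direct phosphonium salt formation from a benzylic alcohol is an acid-promoted SN1-type substitution, in which protonation makes water the leaving group and the ortho-methoxy group stabilises the benzylic cation that triphenylphosphine captures.

Step 2
Reactants: 2 (2,3-dimethoxybenzyl)triphenylphosphonium bromide; 3 isovanillin (3-hydroxy-4-methoxybenzaldehyde)
Product: 5 5-[2-(2,3-dimethoxyphenyl)ethenyl]-2-methoxyphenol (E/Z mixture), via benzylidenephosphorane 4 (not isolated)
Conditions: KOtBu (2.3 equiv), THF–DMF, 0 °C to rt; then 1 M HCl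
Reagents that add atoms: none
Why: This is a Wittig olefination with a semi-stabilised benzylic ylide, in which the extra equivalent of base holds the phenol as a phenoxide that sits meta to the formyl group and so does not deactivate the aldehyde by conjugation, and the alkene geometry is irrelevant because both isomers are saturated in step 3.

Step 3
Reactants: 5 5-[2-(2,3-dimethoxyphenyl)ethenyl]-2-methoxyphenol (E/Z mixture)
Product: 6 5-[2-(2,3-dimethoxyphenyl)ethyl]-2-methoxyphenol
Conditions: H2 (1 atm), 10% Pd/C, EtOAc, rt
Reagents that add atoms: none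
Why: Heterogeneous catalytic hydrogenation of a 1,2-diarylethene over palladium is fast at ambient pressure and leaves the aryl methyl ethers and the phenol untouched, so both alkene isomers converge on one bibenzyl.

Step 4
Reactants: 6 5-[2-(2,3-dimethoxyphenyl)ethyl]-2-methoxyphenol; 7 acryloyl chloride
Product: 8 5-[2-(2,3-dimethoxyphenyl)ethyl]-2-methoxyphenyl prop-2-enoate
Conditions: Et3N (1.5 equiv), CH2Cl2, 0 °C
Reagents that add atoms: none
Why: Base-mediated O-acylation of a phenol by an acid chloride (Schotten–Baumann-type esterification) should outrun oxa-Michael addition to the acrylate at 0 °C, and the methyl ethers are inert.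

Step 5
Reactants: 8 5-[2-(2,3-dimethoxyphenyl)ethyl]-2-methoxyphenyl prop-2-enoate
Product: 9 2-(buta-1,3-dien-2-yloxy)-4-[2-(2,3-dimethoxyphenyl)ethyl]-1-methoxybenzene
Conditions: Cp2Ti(μ-CH2)(μ-Cl)AlMe2 (1.3 equiv, toluene solution), pyridine (cat.), THF, −40 °C to rt; 15% aq NaOH at −10 °C; filtration through basic Al2O3; used promptly
Reagents that add atoms: Cp2Ti(μ-CH2)(μ-Cl)AlMe2 (delivers CH2), C[Al-]1(C)C[Ti]([Cl+]1)(C2C=CC=C2)C3C=CC=C3
Why: In this Tebbe methylenation of an ester the titanium methylidene released by the Lewis base adds to the ester carbonyl by [2+2] cycloaddition and the oxatitanacyclobutane cycloreverts to the enol ether and a strong Ti=O bond, aryl esters and α,β-unsaturated esters being established substrates and carbonyl attack being faster than reaction at the conjugated terminal alkene at low temperature.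

Step 6
Reactants: 10 3-methoxyphenylacetic acid
Product: 12 N-methoxy-2-(3-methoxyphenyl)-N-methylacetamide, via acyl imidazole 11 (not isolated)
Conditions: CDI (1.1 equiv), CH2Cl2, rt; then MeNH(OMe)·HCl (1.2 equiv), rt
Reagents that add atoms: N,O-dimethylhydroxylamine hydrochloride, CNOC.Cl; 1,1'-carbonyldiimidazole, O=C(n1ccnc1)n1ccnc1 (its imidazole unit is held only in 11)
Why: Amide formation through an acyl imidazolide (CDI coupling) runs under neutral conditions, the amine hydrochloride protonating the displaced imidazole, and gives the Weinreb amide needed for a single controlled addition.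

Step 7
Reactants: 12 N-methoxy-2-(3-methoxyphenyl)-N-methylacetamide; 13 ethynylmagnesium bromide (HC≡CMgBr)
Product: 15 1-(3-methoxyphenyl)but-3-yn-2-one, via magnesium chelate 14 (not isolated)
Conditions: HC≡CMgBr (1.5 equiv, THF), THF, −20 to 0 °C; inverse quench into cold 1 M HCl; concentrated cold and used promptly
Reagents that add atoms: none
Why: In this Weinreb ketone synthesis the alkynyl Grignard reagent adds once to give a five-membered magnesium chelate that collapses only in the acidic inverse quench, which also protonates the released N,O-dimethylhydroxylamine so that it cannot add in conjugate fashion to the terminal ynone, and the transient carbinolamine centre vanishes on collapse.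

Step 8
Reactants: 9 2-(buta-1,3-dien-2-yloxy)-4-[2-(2,3-dimethoxyphenyl)ethyl]-1-methoxybenzene; 15 1-(3-methoxyphenyl)but-3-yn-2-one
Product: 16 1-(4-{5-[2-(2,3-dimethoxyphenyl)ethyl]-2-methoxyphenoxy}cyclohexa-1,4-dien-1-yl)-2-(3-methoxyphenyl)ethan-1-one
Conditions: 15 (1.3 equiv), BHT (cat.), degassed toluene, 90 °C, sealed base-washed tube, argon; concentrated and carried on crude
Reagents that add atoms: none
Why: The reaction is a concerted but asynchronous, thermally allowed [π4s+π2s] cycloaddition in which the HOMO of the s-cis 2-aryloxydiene overlaps with the LUMO of the ynone, the CH2 terminus next to the oxygen-bearing carbon bonding to the unsubstituted alkyne carbon and the other diene terminus to the acyl-bearing carbon. The closest known reaction type is the normal-demand Diels–Alder addition of 2-alkoxy-, 2-silyloxy- and 2-aryloxybutadienes to acetylenic ketones and propiolates, which gives 1,4-cyclohexadienes ready for dehydrogenation. Ring B is closed as a six-membered carbocycle by intermolecular [4+2] annulation, both ring bonds arising in one suprafacial event without a tether or a pre-existing ring. No stereocentre is created, because the two new sp3 ring carbons are CH2 groups and the other four ring carbons are sp2. The step needs para (1,4) rather than meta (1,3) regiochemistry, and the oxygen lone pair secures it by placing the largest HOMO coefficient on the CH2 terminus adjacent to C–OAr, matched with the largest LUMO coefficient on the β-carbon of the ynone. It also needs the enol ether to survive, which neutral, acid-free heating with a radical inhibitor should allow, while the adduct is a much poorer dienophile than the ynone and should not react again.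

Step 9
Reactants: 16 1-(4-{5-[2-(2,3-dimethoxyphenyl)ethyl]-2-methoxyphenoxy}cyclohexa-1,4-dien-1-yl)-2-(3-methoxyphenyl)ethan-1-one
Product: 17 1-(4-{5-[2-(2,3-dimethoxyphenyl)ethyl]-2-methoxyphenoxy}phenyl)-2-(3-methoxyphenyl)ethan-1-one
Conditions: DDQ (1.05 equiv), dry toluene, 0 °C to rt; filtration, aq NaHCO3 wash
Reagents that add atoms: none
Why: In this DDQ dehydrogenation of a 1,4-cyclohexadiene, hydride abstraction from a doubly allylic CH2 gives an oxygen-stabilised cyclohexadienyl cation that loses a proton, and the gain of aromaticity should make this far faster at 0 °C than benzylic oxidation of the methoxylated bibenzyl unit when only one equivalent of quinone is present.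

Step 10
Reactants: 17 1-(4-{5-[2-(2,3-dimethoxyphenyl)ethyl]-2-methoxyphenoxy}phenyl)-2-(3-methoxyphenyl)ethan-1-one
Product: 19 4-[2-(2,3-dimethoxyphenyl)ethyl]-1-methoxy-2-{4-[2-(3-methoxyphenyl)ethyl]phenoxy}benzene, via benzylic carbinol 18 (not isolated)
Conditions: Et3SiH (4 equiv), CF3CO2H, CH2Cl2, 0 °C to rt; aq NaHCO3 work-up
Reagents that add atoms: none
Why: In this ionic hydrogenation (Kursanov–Parnes reduction) of an aryl ketone, hydride transfer to the protonated carbonyl gives the benzylic alcohol, which ionises in trifluoroacetic acid to a cation stabilised by the para-aryloxy group and is reduced again by the silane, the diaryl ether and methyl ethers being inert and the racemic carbinol centre disappearing.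

Step 11
Reactants: 19 4-[2-(2,3-dimethoxyphenyl)ethyl]-1-methoxy-2-{4-[2-(3-methoxyphenyl)ethyl]phenoxy}benzene
Product: 21 3-[2-(4-hydroxy-3-{4-[2-(3-hydroxyphenyl)ethyl]phenoxy}phenyl)ethyl]benzene-1,2-diol, via aryloxyboron bromide 20 (not isolated)
Conditions: BBr3 (8 equiv, 1 M in CH2Cl2), CH2Cl2, −78 °C to rt, argon; then ice-water, degassed work-up
Reagents that add atoms: boron tribromide, BrB(Br)Br (boron and bromine are held only in 20)
Why: In this Lewis-acid cleavage of aryl methyl ethers with BBr3 each methoxy oxygen coordinates boron and bromide removes the methyl group by SN2 displacement, whereas the diaryl ether has no sp3 carbon on oxygen and survives, and hydrolysis of the aryl borates releases the four phenols.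

Compound list
1 | 2,3-dimethoxybenzyl alcohol | COc1cccc(CO)c1OC | starting material
2 | (2,3-dimethoxybenzyl)triphenylphosphonium bromide | COc1cccc(C[P+](c2ccccc2)(c2ccccc2)c2ccccc2)c1OC.[Br-] | intermediate
3 | isovanillin (3-hydroxy-4-methoxybenzaldehyde) | COc1ccc(C=O)cc1O | starting material
4 | (2,3-dimethoxybenzylidene)triphenylphosphorane | COc1cccc(C=P(c2ccccc2)(c2ccccc2)c2ccccc2)c1OC | intermediate (not isolated)
5 | 5-[2-(2,3-dimethoxyphenyl)ethenyl]-2-methoxyphenol, E/Z mixture, geometry not defined | COc1ccc(C=Cc2cccc(OC)c2OC)cc1O | intermediate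
6 | 5-[2-(2,3-dimethoxyphenyl)ethyl]-2-methoxyphenol | COc1ccc(CCc2cccc(OC)c2OC)cc1O | intermediate
7 | acryloyl chloride | C=CC(=O)Cl | starting material
8 | 5-[2-(2,3-dimethoxyphenyl)ethyl]-2-methoxyphenyl prop-2-enoate | C=CC(=O)Oc1cc(CCc2cccc(OC)c2OC)ccc1OC | intermediate
9 | 2-(buta-1,3-dien-2-yloxy)-4-[2-(2,3-dimethoxyphenyl)ethyl]-1-methoxybenzene | C=CC(=C)Oc1cc(CCc2cccc(OC)c2OC)ccc1OC | intermediate
10 | 3-methoxyphenylacetic acid | COc1cccc(CC(=O)O)c1 | starting material
11 | 1-(imidazol-1-yl)-2-(3-methoxyphenyl)ethan-1-one | COc1cccc(CC(=O)n2ccnc2)c1 | intermediate (not isolated)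
12 | N-methoxy-2-(3-methoxyphenyl)-N-methylacetamide | COc1cccc(CC(=O)N(C)OC)c1 | intermediate
13 | ethynylmagnesium bromide | C#C[Mg]Br | starting material
14 | bromomagnesium alkoxide of the tetrahedral adduct, 2-[methoxy(methyl)amino]-1-(3-methoxyphenyl)but-3-yn-2-olate (racemic) | COc1cccc(CC(O[Mg]Br)(C#C)N(C)OC)c1 | intermediate (not isolated)
15 | 1-(3-methoxyphenyl)but-3-yn-2-one | C#CC(=O)Cc1cccc(OC)c1 | intermediate
16 | 1-(4-{5-[2-(2,3-dimethoxyphenyl)ethyl]-2-methoxyphenoxy}cyclohexa-1,4-dien-1-yl)-2-(3-methoxyphenyl)ethan-1-one | COc1cccc(CC(=O)C2=CCC(Oc3cc(CCc4cccc(OC)c4OC)ccc3OC)=CC2)c1 | intermediate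
17 | 1-(4-{5-[2-(2,3-dimethoxyphenyl)ethyl]-2-methoxyphenoxy}phenyl)-2-(3-methoxyphenyl)ethan-1-one | COc1cccc(CC(=O)c2ccc(Oc3cc(CCc4cccc(OC)c4OC)ccc3OC)cc2)c1 | intermediate
18 | 1-(4-{5-[2-(2,3-dimethoxyphenyl)ethyl]-2-methoxyphenoxy}phenyl)-2-(3-methoxyphenyl)ethan-1-ol (racemic) | COc1cccc(CC(O)c2ccc(Oc3cc(CCc4cccc(OC)c4OC)ccc3OC)cc2)c1 | intermediate (not isolated)
19 | 4-[2-(2,3-dimethoxyphenyl)ethyl]-1-methoxy-2-{4-[2-(3-methoxyphenyl)ethyl]phenoxy}benzene | COc1cccc(CCc2ccc(Oc3cc(CCc4cccc(OC)c4OC)ccc3OC)cc2)c1 | intermediate
20 | boron aryloxide of the target: rings A and C as O-dibromoboryl ethers, ring D as the 2-bromo-1,3,2-benzodioxaborole | BrB(Br)Oc1cccc(CCc2ccc(Oc3cc(CCc4cccc5OB(Br)Oc45)ccc3OB(Br)Br)cc2)c1 | intermediate (not isolated)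
21 | 3-[2-(4-hydroxy-3-{4-[2-(3-hydroxyphenyl)ethyl]phenoxy}phenyl)ethyl]benzene-1,2-diol (CNP0185459.0) | Oc1cccc(CCc2ccc(Oc3cc(CCc4cccc(O)c4O)ccc3O)cc2)c1 | target

Total step count: 11.
Longest linear sequence: 9 steps (steps 1–5 and 8–11, from 1); the ynone branch (steps 6–7) joins at step 8.

Steps most likely to fail

Step 8. Thermal oligomerisation of the diene or decomposition of the enolisable ynone may outpace the cycloaddition. Regiocontrol may also be incomplete, or adventitious acid may hydrolyse the enol ether. The fallback sets out from phenol 6 and makes the diaryl ether by nucleophilic aromatic substitution instead of building ring B. Heating 6 with 4-fluorobenzaldehyde and K2CO3 in DMF at about 130 °C should give 4-{5-[2-(2,3-dimethoxyphenyl)ethyl]-2-methoxyphenoxy}benzaldehyde F1. Commercial (3-methoxybenzyl)triphenylphosphonium chloride and KOtBu in THF give the ylide (3-methoxybenzylidene)triphenylphosphorane F2 in the flask. Its Wittig reaction with F1 should give 4-[2-(2,3-dimethoxyphenyl)ethyl]-1-methoxy-2-{4-[2-(3-methoxyphenyl)ethenyl]phenoxy}benzene F3 as an E/Z mixture. Hydrogenation of F3 (H2, 10% Pd/C, EtOAc) returns to the route at 19.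

Step 5. The titanium methylidene may engage the acrylate alkene, or the acrylate may polymerise. The Lewis-acidic aluminium by-product may also hydrolyse or oligomerise the dienyl ether during work-up. The fallback sets out from phenol 6 and forms the branched C–O bond by Tsuji–Trost chemistry, then makes the diene by elimination, with no ester methylenation. Phenol 6 and 3,4-epoxybut-1-ene with Pd2(dba)3·CHCl3 (a zerovalent palladium source) and PPh3 in THF should give racemic 2-{5-[2-(2,3-dimethoxyphenyl)ethyl]-2-methoxyphenoxy}but-3-en-1-ol F4. The alkoxide of the π-allyl intermediate should deliver the phenol to the adjacent carbon, which gives the branched isomer. Mesylation (MsCl, Et3N, CH2Cl2, 0 °C) should give racemic 2-{5-[2-(2,3-dimethoxyphenyl)ethyl]-2-methoxyphenoxy}but-3-en-1-yl methanesulfonate F5. E2 elimination with KOtBu in THF at 0 °C removes the allylic, oxygen-bearing C2–H, as in the classical preparation of aryl vinyl ethers from 2-aryloxyethyl halides, and returns to the route at 9.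

Step 7. The released N,O-dimethylhydroxylamine may add in conjugate fashion to the ynone during the quench. The Grignard reagent may enolise the arylacetamide, or the terminal ynone may oligomerise on concentration. The fallback sets out from Weinreb amide 12 and reaches the ynone by oxidation of a propargylic alcohol, so no amine is present when the ynone forms. Reduction of 12 with i-Bu2AlH in THF at −78 °C should give the diisobutylaluminium hemiaminal of 12 F6. Work-up with aqueous potassium sodium tartrate (KNaC4H4O6) releases (3-methoxyphenyl)acetaldehyde F7, which is used crude. Addition of ethynylmagnesium bromide 13 in THF at −78 to 0 °C, followed by a dilute HCl quench, should give racemic 1-(3-methoxyphenyl)but-3-yn-2-ol F8. Oxidation of F8 with Dess–Martin periodinane in CH2Cl2 at rt returns to the route at 15.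

Further compounds
F1 | step 8 | 4-{5-[2-(2,3-dimethoxyphenyl)ethyl]-2-methoxyphenoxy}benzaldehyde | COc1ccc(CCc2cccc(OC)c2OC)cc1Oc1ccc(C=O)cc1
F2 | step 8 | (3-methoxybenzylidene)triphenylphosphorane | COc1cccc(C=P(c2ccccc2)(c2ccccc2)c2ccccc2)c1
F3 | step 8 | 4-[2-(2,3-dimethoxyphenyl)ethyl]-1-methoxy-2-{4-[2-(3-methoxyphenyl)ethenyl]phenoxy}benzene (E/Z mixture) | COc1cccc(C=Cc2ccc(Oc3cc(CCc4cccc(OC)c4OC)ccc3OC)cc2)c1
F4 | step 5 | 2-{5-[2-(2,3-dimethoxyphenyl)ethyl]-2-methoxyphenoxy}but-3-en-1-ol (racemic) | C=CC(CO)Oc1cc(CCc2cccc(OC)c2OC)ccc1OC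
F5 | step 5 | 2-{5-[2-(2,3-dimethoxyphenyl)ethyl]-2-methoxyphenoxy}but-3-en-1-yl methanesulfonate (racemic) | C=CC(COS(C)(=O)=O)Oc1cc(CCc2cccc(OC)c2OC)ccc1OC
F6 | step 7 | diisobutylaluminium 1-[methoxy(methyl)amino]-2-(3-methoxyphenyl)ethan-1-olate (racemic) | COc1cccc(CC(O[Al](CC(C)C)CC(C)C)N(C)OC)c1
F7 | step 7 | (3-methoxyphenyl)acetaldehyde | COc1cccc(CC=O)c1
F8 | step 7 | 1-(3-methoxyphenyl)but-3-yn-2-ol (racemic) | C#CC(O)Cc1cccc(OC)c1
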